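## Retrosynthetic overview

- The target is read as (1R,2R,3R)-1-(3,4-dimethoxyphenyl)-6,7-dimethoxy-2,3-dimethyltetralin: aryl at C1 trans to the C2 methyl, C2 and C3 methyls cis (erythro). Ring B is opened at C1–C8a together with the C1–aryl bond: aldehyde 10 plus an aryl Grignard reagent gives a benzylic cation that closes by Friedel–Crafts alkylation.
- Aldehyde 10 ⇐ acid 8 ⇐ keto acid 6 ⇐ meso anhydride 2 + arylzinc. The erythro C2/C3 pair is the opened form of cis-2,3-dimethylsuccinic anhydride, so one catalytic, enantiotopic-group-selective arylation fixes both methyl centres; C1 is relayed from C2 in the ring closure.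
- Ring order: both benzene rings are bought (ring A arrives with the arylzinc, the pendant ring with the Grignard reagent). Ring B (C1, C2, C3, C4, C4a, C8a) is the only ring made and is closed last.
- Enabling feature: C1 carries two identical 3,4-dimethoxyphenyl units. The pendant one stabilises a cation at C1 through its para methoxy group; ring A, tied to C1 through C2–C3–C4, offers C8a (para to the C6 methoxy group) for a six-membered closure. The benzylic oxygen at C4 is removed early so that the two chain ends never become equivalent.

Key step: step 6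

Assumption: in step 2 the (S)-configured t-Bu-PHOX ligand is taken to direct the aryl group to the carbonyl next to the (S)-configured ring carbon of 2; if the sense of induction proves opposite, the (R)-ligand is used and nothing else changes.

## Route

Step 1
Reactants: 1 meso-2,3-dimethylsuccinic acid
Product: 2 cis-3,4-dimethyloxolane-2,5-dione (meso anhydride)
Conditions: AcCl (neat), reflux, 2 h; evaporate
Reagents that add atoms: none
Why: Cyclodehydration of a 1,4-diacid by acetyl chloride (via the mixed anhydride) closes the five-membered anhydride under non-basic conditions and in a short reaction time, so the two methine centres are not epimerised and the cis (meso) relationship is kept.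

Step 2
Reactants: 2 cis-3,4-dimethyloxolane-2,5-dione; 3 4-bromo-1,2-dimethoxybenzene
Product: 6 (2R,3S)-4-(3,4-dimethoxyphenyl)-2,3-dimethyl-4-oxobutanoic acid, via (3,4-dimethoxyphenyl)lithium 4 (not isolated), via (3,4-dimethoxyphenyl)zinc triflate 5 (not isolated)
Conditions: 3 (1.7 equiv), n-BuLi, THF, −78 °C; Zn(OTf)2, −78 °C → rt; then 2, [Rh(cod)Cl]2 (4 mol%), (S)-t-Bu-PHOX (8 mol%), DMF, 50 °C; 1 M HCl work-up
Reagents that add atoms: none
Why: Rhodium-catalysed enantioselective acylative cross-coupling of a halide-free arylzinc reagent with a cyclic meso anhydride (desymmetrisation), in which monovalent rhodium bound to the chiral P,N ligand inserts into one of the two enantiotopic acyl–oxygen bonds and the acyl rhodium is arylated by transmetalation and reductive elimination, so that both methyl-bearing centres (erythro by meso origin) are fixed in the absolute sense in one event while the zinc carboxylate end stays inert.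

Step 3
Reactants: 6 (2R,3S)-4-(3,4-dimethoxyphenyl)-2,3-dimethyl-4-oxobutanoic acid
Product: 8 (2R,3R)-4-(3,4-dimethoxyphenyl)-2,3-dimethylbutanoic acid, via benzylic hydroxy acid 7 (not isolated)
Conditions: H2 (4 atm), 10% Pd/C, AcOH, HClO4 (cat.), rt
Reagents that add atoms: none
Why: Catalytic hydrogenolysis of an electron-rich aryl ketone through the benzylic alcohol (the classical reduction of aroylpropionic acids) removes the benzylic oxygen without involving the two methine centres, and it makes C4 a methylene group so that the two chain ends stay different later.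

Step 4
Reactants: 8 (2R,3R)-4-(3,4-dimethoxyphenyl)-2,3-dimethylbutanoic acid
Product: 9 (2R,3R)-4-(3,4-dimethoxyphenyl)-2,3-dimethylbutan-1-ol
Conditions: BH3·SMe2, THF, 0 °C → rt; H2O
Reagents that add atoms: none
Why: Borane reduces the carboxylic acid chemoselectively through the acyloxyborane under non-basic conditions, so the α-methyl centre is not enolised.

Step 5
Reactants: 9 (2R,3R)-4-(3,4-dimethoxyphenyl)-2,3-dimethylbutan-1-ol
Product: 10 (2R,3R)-4-(3,4-dimethoxyphenyl)-2,3-dimethylbutanal
Conditions: TEMPO (10 mol%), PhI(OAc)2 (1.1 equiv), CH2Cl2, rt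
Reagents that add atoms: none
Why: Oxoammonium (TEMPO) oxidation with PhI(OAc)2 as the terminal oxidant stops at the aldehyde and is non-basic, so the α-methyl centre of the aldehyde keeps its configuration.

Step 6
Reactants: 10 (2R,3R)-4-(3,4-dimethoxyphenyl)-2,3-dimethylbutanal; 11 (3,4-dimethoxyphenyl)magnesium bromide (commercial solution in THF)
Product: 13 (1R,2R,3R)-1-(3,4-dimethoxyphenyl)-6,7-dimethoxy-2,3-dimethyl-1,2,3,4-tetrahydronaphthalene, via diaryl carbinol 12 (not isolated)
Conditions: 11 (1.3 equiv), THF, −78 → 0 °C; then volatiles removed, CH2Cl2 (high dilution), CF3CO2H (10 equiv), −20 → 0 °C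
Reagents that add atoms: none
Why: The aryl Grignard reagent adds to aldehyde 10 (1,2-addition, facial selectivity irrelevant) and TFA then protonates the magnesium alkoxide and ionises both epimers of carbinol 12 to one benzylic cation at C1, stabilised as a quinoid oxocarbenium ion by the para methoxy group of the new pendant ring, which ring A attacks through the carbon para to its 3-methoxy group (future C8a) with loss of a proton. The closest known reaction type is the acid-mediated Friedel–Crafts cyclialkylation of 1,4-diarylbutan-1-ols to 1-aryltetralins, here run directly on the crude adduct of the Grignard addition. Ring B (C1, C2, C3, C4, C4a, C8a) is closed as a six-membered ring by electrophilic aromatic substitution, 6-exo with respect to the cation π system (aryl participation of the Ar2-6 kind), through a chair-like transition state. The only new stereocentre, C1, is set by the C2 methyl centre: allylic 1,3-strain keeps the C2–H bond in the plane of the cation, the chain leading to ring A lies on one face and the C2 methyl on the other, so the 3,4-dimethoxyphenyl group should end pseudo-equatorial and trans to the C2 methyl (1R), whatever the carbinol configuration and although the C3 methyl is then axial. The step needs regioselectivity on ring A (para, not ortho, to the 3-methoxy group: secured by the directing effect and by crowding at the carbon between chain and methoxy), facial selectivity at C1 (secured as described) and capture of the cation faster than loss of the C2 proton (secured by the six-atom tether to an electron-rich arene, low temperature and dilution). Only ring A can be the nucleophile, because C4 is already a methylene group and the pendant ring is conjugated to the cation.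

## Compound list

1 | meso-2,3-dimethylsuccinic acid, (2R,3S) | OC(=O)[C@H](C)[C@H](C)C(=O)O | starting material
2 | cis-3,4-dimethyloxolane-2,5-dione (meso, 3R,4S) | O=C1OC(=O)[C@H](C)[C@@H]1C | intermediate
3 | 4-bromo-1,2-dimethoxybenzene | COc1ccc(Br)cc1OC | starting material
4 | (3,4-dimethoxyphenyl)lithium | [Li]c1ccc(OC)c(OC)c1 | intermediate (not isolated)
5 | (3,4-dimethoxyphenyl)zinc triflate | COc1ccc([Zn]OS(=O)(=O)C(F)(F)F)cc1OC | intermediate (not isolated)
6 | (2R,3S)-4-(3,4-dimethoxyphenyl)-2,3-dimethyl-4-oxobutanoic acid | OC(=O)[C@H](C)[C@H](C)C(=O)c1ccc(OC)c(OC)c1 | intermediate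
7 | (2R,3S)-4-(3,4-dimethoxyphenyl)-4-hydroxy-2,3-dimethylbutanoic acid (both C4 epimers) | OC(=O)[C@H](C)[C@H](C)C(O)c1ccc(OC)c(OC)c1 | intermediate (not isolated)
8 | (2R,3R)-4-(3,4-dimethoxyphenyl)-2,3-dimethylbutanoic acid | OC(=O)[C@H](C)[C@H](C)Cc1ccc(OC)c(OC)c1 | intermediate
9 | (2R,3R)-4-(3,4-dimethoxyphenyl)-2,3-dimethylbutan-1-ol | OC[C@H](C)[C@H](C)Cc1ccc(OC)c(OC)c1 | intermediate
10 | (2R,3R)-4-(3,4-dimethoxyphenyl)-2,3-dimethylbutanal | O=C[C@H](C)[C@H](C)Cc1ccc(OC)c(OC)c1 | intermediate
11 | (3,4-dimethoxyphenyl)magnesium bromide | COc1ccc([Mg]Br)cc1OC | starting material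
12 | (2R,3R)-1,4-bis(3,4-dimethoxyphenyl)-2,3-dimethylbutan-1-ol (both C1 epimers) | COc1ccc(cc1OC)C(O)[C@H](C)[C@H](C)Cc1ccc(OC)c(OC)c1 | intermediate (not isolated)
13 | (1R,2R,3R)-1-(3,4-dimethoxyphenyl)-6,7-dimethoxy-2,3-dimethyl-1,2,3,4-tetrahydronaphthalene | COc1ccc([C@@H]2c3cc(OC)c(OC)cc3C[C@@H](C)[C@H]2C)cc1OC | target

## Step count and risks

Total steps: 6. Longest linear sequence: 6 steps (1 → 2 → 6 → 8 → 9 → 10 → 13).

Steps most likely to fail:

Step 6. The one-pot union can fail before the ring closes: the basic Grignard reagent may enolise aldehyde 10 and erode the C2 centre, and magnesium salts and residual ether from the addition may retard ionisation, so that the carbinol is recovered or the cation loses the C2 proton. The fallback sets out from acid 8 and comes back at carbinol 12. Acid 8 is converted (1,1'-carbonyldiimidazole, then MeNH(OMe)·HCl, CH2Cl2, rt) into the Weinreb amide (2R,3R)-4-(3,4-dimethoxyphenyl)-N-methoxy-N,2,3-trimethylbutanamide F1. Grignard reagent 11 (THF, 0 °C; aqueous NH4Cl quench) adds once to F1, because the magnesium chelate survives until work-up, and should give the aryl ketone (2R,3R)-1,4-bis(3,4-dimethoxyphenyl)-2,3-dimethylbutan-1-one F2, so that no enolisable aldehyde is ever exposed to the organometallic. NaBH4 (MeOH, 0 °C) reduces F2 to 12, which is now isolated, freed from salts and cyclised to 13 in a separate operation (CF3CO2H, CH2Cl2, −20 → 0 °C).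

Step 2. The electron-rich arylzinc may transmetalate slowly or the chiral ligand may discriminate the two enantiotopic carbonyl groups incompletely, giving low conversion or insufficient enantiomeric purity. The fallback sets out from anhydride 2 and comes back at keto acid 6. Cinchona-alkaloid-mediated enantioselective methanolysis (quinidine or quinine, whichever gives the needed antipode, MeOH, toluene, −55 °C) should give the hemiester (2S,3R)-4-methoxy-2,3-dimethyl-4-oxobutanoic acid F3. SOCl2 converts it into the acid chloride methyl (2R,3S)-4-chloro-2,3-dimethyl-4-oxobutanoate F4. Friedel–Crafts acylation of 1,2-dimethoxybenzene (SnCl4, CH2Cl2, −20 °C; para to a methoxy group) gives the keto ester methyl (2R,3S)-4-(3,4-dimethoxyphenyl)-2,3-dimethyl-4-oxobutanoate F5. Mild ester cleavage (Me3SnOH, 1,2-dichloroethane, 70 °C) then gives 6.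

Step 3. Acid-catalysed enolisation of the aryl ketone may epimerise C3 before the carbonyl is reduced, or the reduction may stall at the lactone stage. The fallback sets out from keto acid 6 and comes back at acid 8. NaBH4 (MeOH, 0 °C) reduces the ketone first under non-enolising conditions to hydroxy acid 7, which on acidification (1 M HCl) closes to the lactone (3R,4S)-5-(3,4-dimethoxyphenyl)-3,4-dimethyloxolan-2-one F6 (both C5 epimers). Ionic hydrogenation (Et3SiH, BF3·OEt2, CH2Cl2, 0 °C) then cleaves the benzylic C–O bond of F6 to give 8.

Further compounds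
F1 | step 6 | (2R,3R)-4-(3,4-dimethoxyphenyl)-N-methoxy-N,2,3-trimethylbutanamide | CON(C)C(=O)[C@H](C)[C@H](C)Cc1ccc(OC)c(OC)c1
F2 | step 6 | (2R,3R)-1,4-bis(3,4-dimethoxyphenyl)-2,3-dimethylbutan-1-one | COc1ccc(cc1OC)C(=O)[C@H](C)[C@H](C)Cc1ccc(OC)c(OC)c1
F3 | step 2 | (2S,3R)-4-methoxy-2,3-dimethyl-4-oxobutanoic acid | COC(=O)[C@H](C)[C@H](C)C(=O)O
F4 | step 2 | methyl (2R,3S)-4-chloro-2,3-dimethyl-4-oxobutanoate | COC(=O)[C@H](C)[C@H](C)C(=O)Cl
F5 | step 2 | methyl (2R,3S)-4-(3,4-dimethoxyphenyl)-2,3-dimethyl-4-oxobutanoate | COC(=O)[C@H](C)[C@H](C)C(=O)c1ccc(OC)c(OC)c1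
F6 | step 3 | (3R,4S)-5-(3,4-dimethoxyphenyl)-3,4-dimethyloxolan-2-one (both C5 epimers) | O=C1[C@H](C)[C@H](C)C(c2ccc(OC)c(OC)c2)O1
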